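**Assumption (one line):** Valtrate (C22H30O8, CAS 18296-44-1) is purchasable as an isolated reference standard. It already has the target skeleton, the C1 and C11 isovalerates, the C7 acetate and the (1S,7S,8R,9S) configuration. The target differs from it only in having a C8 tertiary alcohol and a C10 salicylate ester where valtrate has a C8/C10 spiro-epoxide.

## Retrosynthetic overview
1. Disconnect the C10–O ester bond of the target. This is a retro epoxide opening: the C8 tertiary OH and the C10 salicylate arise together from one epoxide and one carboxylic acid.
2. That gives valtrate (spiro-epoxide at C8/C10) and salicylic acid.
3. No ring is formed in this route. The cyclopentene ring and the dihydropyran acylal ring both come from valtrate.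
4. C1, C7, C8 and C9 come from valtrate and are untouched. C8 keeps its configuration because only the C10–O bond is made.

## Forward route

**Step 1**
- Reactants: **1** valtrate; **2** salicylic acid
- Product: **3** target
- Conditions: salicylic acid (2.0 equiv), Et3N (2.0 equiv), DMF, 35–40 °C, N2, dark, 24–48 h. Purify on neutral silica or by reverse-phase HPLC.
- Reagents that add atoms: salicylic acid, OC(=O)c1ccccc1O (this is compound **2**). Et3N, CCN(CC)CC, leaves no atoms in the product.
- Why: Epoxide ring opening (SN2) by the triethylammonium salicylate carboxylate. Under basic to neutral conditions it attacks the unhindered primary C10 and does not ionise at the tertiary C8. The C8–O bond is never broken, so the 8R carbinol keeps valtrate's configuration, and no new stereocentre forms because C10 is achiral. Et3N (pKa of Et3NH+ ≈ 10.7) does not deprotonate the salicylate phenol (pKa ≈ 13), so the carboxylate is the only nucleophile, and Et3NH+ protonates the C8 alkoxide. The C1 acylal, the C3=C4/C5=C6 diene, the C7 acetate and the C11 isovalerate are not nucleophile-sensitive under these mild conditions.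

**Atom check:** C22H30O8 + C7H6O3 = C29H36O11, which is the formula of the target.

## Compound list
| No. | Name | SMILES | Role |
|---|---|---|---|
| 1 | Valtrate | CC(=O)O[C@H]1C=C2C(COC(=O)CC(C)C)=CO[C@@H](OC(=O)CC(C)C)[C@@H]2[C@@]13CO3 | starting material |
| 2 | Salicylic acid | OC(=O)c1ccccc1O | starting material |
| 3 | Target | CC(=O)O[C@H]1C=C2C(COC(=O)CC(C)C)=CO[C@@H](OC(=O)CC(C)C)[C@@H]2[C@@]1(O)COC(=O)c1ccccc1O | target |

## Summary
- Total step count: 1
- Longest linear sequence: 1 step
- The route has only one step, so the three most likely failure points are three distinct failure modes within it:
  1. **Regioselectivity and acid sensitivity.** Opening at tertiary C8, or ionisation of the C1 acylal or allylic C7 acetate, would give rearranged or decomposed material. Fallback (different approach): buffered hydrolysis of **1** to the 8,10-diol, then selective primary esterification with 2-(TBSO)benzoic acid (EDC/DMAP) and mild desilylation with TBAF/AcOH.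
  2. **Valtrate instability to base and heat.** Loss of the C1 isovalerate and diene degradation would give baldrinal-type products. Fallback (different approach): go through a halohydrin (ring-open **1** to the C10 halide/C8 alcohol at low temperature), then displace the primary halide with cesium salicylate.
  3. **Phenol interference or acyl migration.** O-alkylation by the phenol, or C7/C10 acyl transfer to the tertiary alkoxide, would lower yield. Fallback (different approach): open the epoxide with 2-acetoxybenzoic acid (aspirin) carboxylate, then remove only the aryl acetate with hydrazinium acetate.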